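## Retrosynthetic overview
1. The dihydrofuran ring is opened at its O–C2 bond. This leads back to the (S)-epoxide of a prenyl side chain, and from there to isowighteone (3'-prenylgenistein). One catalytic asymmetric operation makes both C–O bonds (O-transfer, then invertive 5-exo closure) and sets the only stereocentre.
2. Isowighteone is cut at the aryl–prenyl bond to give 3'-bromogenistein and prenyl-Bpin.
3. In 3'-bromogenistein the γ-pyranone is opened (C2 comes from DMF, closure is O1–C2) to a deoxybenzoin. This comes from phloroglucinol and (3-bromo-4-hydroxyphenyl)acetic acid.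
4. Ring order: both benzene rings are bought, the pyranone is formed in step 1, and the dihydrofuran is formed last in step 3. No protecting groups are used.

Assumption: CIP analysis of the given SMILES gives (R). Catalyst P is Boc-Asp-Pro-Aib-Phe-NMe2 (Pro opposite in configuration to Asp and Phe; name and SMILES written without stereodescriptors), CC(C)(C)OC(=O)NC(CC(=O)O)C(=O)N1CCCC1C(=O)NC(C)(C)C(=O)NC(Cc1ccccc1)C(=O)N(C)C, made separately by routine peptide coupling and not counted. Its sense of induction cannot be predicted safely, so a test on 2-prenylphenol fixes which of the two equally accessible mirror-image peptides is used.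

## Route

Step 1
Reactants: 1 phloroglucinol; 2 (3-bromo-4-hydroxyphenyl)acetic acid
Product: 5 3'-bromogenistein, via deoxybenzoin 3 (not isolated), via enaminoketone 4 (not isolated)
Conditions: BF3·OEt2 (solvent), 85 °C, 1.5 h; cool to 10 °C, DMF, then MsCl (3 equiv) in DMF, 55–70 °C, 2 h; pour into aq NaOAc, filter, recrystallise (aq EtOH)
Reagents that add atoms: N,N-dimethylformamide, CN(C)C=O
Why: BF3-promoted Friedel–Crafts C-acylation of symmetric phloroglucinol (only one mono-acyl isomer is possible) gives the chelated deoxybenzoin, whose methylene is aminomethylenated by the DMF/MsCl Vilsmeier-type iminium salt and then closes by attack of an ortho-OH with loss of Me2NH (deoxybenzoin route to isoflavones, the standard one-pot genistein procedure); no stereocentre is formed.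

Step 2
Reactants: 5 3'-bromogenistein; 6 prenylboronic acid pinacol ester (1.8 equiv)
Product: 7 isowighteone (3'-prenylgenistein)
Conditions: Pd-PEPPSI-IPent (3 mol %), K3PO4 (5 equiv), degassed THF/H2O 4:1, 65 °C, 6 h; acidify to pH 5, extract (EtOAc)
Reagents that add atoms: none
Why: In this Suzuki–Miyaura allyl–aryl cross-coupling the very bulky NHC ligand lets the allyl-Pd species equilibrate and reductively eliminate at the unsubstituted terminus, giving the linear prenyl arene rather than the reverse-prenyl isomer; C–Br is the only site for oxidative addition, the phenols are merely present as phenoxides, and no stereocentre is formed.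

Step 3
Reactants: 7 isowighteone
Product: 9 (R)-5,7-dihydroxy-3-[2-(2-hydroxypropan-2-yl)-2,3-dihydro-1-benzofuran-5-yl]-4H-chromen-4-one (CNP0200981.1), via (S)-epoxide 8 (not isolated)
Conditions: P (10 mol %, the single enantiomer that delivers (S)-8), DMAP (10 mol %), HOBt·H2O (10 mol %), DIC (1.5 equiv, slow addition), 30 % aq H2O2 (2 equiv), CH2Cl2/EtOAc 4:1 (0.02 M), 0 °C, 24 h; aq Na2SO3 wash, swap solvent to THF; DBU (3 equiv), 0 °C to rt, 2 h; pH 5 work-up, recrystallise to raise ee
Reagents that add atoms: hydrogen peroxide, OO
Why: Proposed new method: phenol-directed catalytic enantioselective epoxidation by a peptide-bound aspartyl peracid, followed by stereospecific ring closure. DIC/H2O2 (with the DMAP/HOBt shuttle) turns the Asp side chain of P into its peracid, and the 4'-OH next to the prenyl group hydrogen-bonds to the strongly accepting C-terminal tertiary-amide carbonyl of the Pro-Aib β-turn, so with the chosen enantiomer the concerted butterfly transition state delivers oxygen to the Si face of C2'' of the only electron-rich alkene (the chromone C2=C3 is electron-poor, and the phenol rings are inert to peracids at 0 °C); this sets the stereocentre as (S) in 8. DBU then forms the 4'-phenoxide, which opens the epoxide at the less substituted carbon by SN2 5-exo-tet attack with clean inversion, giving the (R)-dihydrobenzofuran and releasing the tertiary alcohol, while basic conditions suppress the acid-type 6-endo opening to the chromanol. The closest known reaction types are aspartyl-peptide peracid epoxidations directed by carbamate or allylic hydroxyl groups, and the racemic mCPBA epoxidation–cyclisation of o-prenylphenols; a phenol OH as the directing group, an o-prenylphenol substrate and catalyst P itself are untested.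

## Compound list
1 | phloroglucinol (benzene-1,3,5-triol) | Oc1cc(O)cc(O)c1 | starting material
2 | (3-bromo-4-hydroxyphenyl)acetic acid | OC(=O)Cc1ccc(O)c(Br)c1 | starting material
3 | 2-(3-bromo-4-hydroxyphenyl)-1-(2,4,6-trihydroxyphenyl)ethan-1-one (deoxybenzoin) | O=C(Cc1ccc(O)c(Br)c1)c1c(O)cc(O)cc1O | intermediate
4 | 2-(3-bromo-4-hydroxyphenyl)-3-(dimethylamino)-1-(2,4,6-trihydroxyphenyl)prop-2-en-1-one (enaminoketone, alkene geometry irrelevant) | CN(C)C=C(c1ccc(O)c(Br)c1)C(=O)c1c(O)cc(O)cc1O | intermediate
5 | 3'-bromogenistein, 3-(3-bromo-4-hydroxyphenyl)-5,7-dihydroxy-4H-chromen-4-one | O=c1c(-c2ccc(O)c(Br)c2)coc2cc(O)cc(O)c12 | intermediate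
6 | prenylboronic acid pinacol ester, 4,4,5,5-tetramethyl-2-(3-methylbut-2-en-1-yl)-1,3,2-dioxaborolane | CC(C)=CCB1OC(C)(C)C(C)(C)O1 | starting material
7 | isowighteone, 5,7-dihydroxy-3-[4-hydroxy-3-(3-methylbut-2-en-1-yl)phenyl]-4H-chromen-4-one | CC(C)=CCc1cc(-c2coc3cc(O)cc(O)c3c2=O)ccc1O | intermediate
8 | 3-(3-{[(2S)-3,3-dimethyloxiran-2-yl]methyl}-4-hydroxyphenyl)-5,7-dihydroxy-4H-chromen-4-one | CC1(C)O[C@H]1Cc1cc(-c2coc3cc(O)cc(O)c3c2=O)ccc1O | intermediate
9 | (R)-5,7-dihydroxy-3-[2-(2-hydroxypropan-2-yl)-2,3-dihydro-1-benzofuran-5-yl]-4H-chromen-4-one | CC(C)(O)[C@H]1Cc2cc(-c3coc4cc(O)cc(O)c4c3=O)ccc2O1 | target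

## Step count
Total step count: 3. Longest linear sequence: 3.

## Steps most likely to fail

**1. Step 3 (the new step).**
- Risks:
  - The ee may be low, because 7 needs a partly polar solvent that competes for the directing hydrogen bond.
  - The acidic 7-OH may consume DIC.
  - Some 6-endo chromanol may form before the base is added.
- The fallback uses known chemistry. It sets out from 7 and comes back at 9.
- Silylation of 7 (TBSCl 2.2 equiv, imidazole, DMF, rt; the chelated 5-OH stays free) gives 7,4'-bis-O-TBS-isowighteone F1.
- Shi epoxidation follows, with the L-fructose-derived (ent-Shi) ketone (30 mol %), Oxone, K2CO3/borate-EDTA buffer at pH 10.5, MeCN/dimethoxymethane, 0 °C. It gives the (S)-epoxide bis-TBS ether F2. The D-fructose ketone gives (R)-epoxides from R-CH2-CH=CMe2 olefins, so its enantiomer is needed.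
- TBAF (2.2 equiv, THF, 0 °C) frees the 4'-phenoxide, which closes 5-exo with inversion to 9.

**2. Step 2.**
- Risks:
  - Oxidative addition into the electron-rich bromophenoxide may be slow.
  - Compound 6 may protodeboronate.
  - Some reverse-prenyl isomer may form.
- The fallback sets out from 5 and comes back at 7. It masks the phenols and switches to a neutral, base-free tin coupling.
- Ac2O/pyridine/DMAP gives 3'-bromogenistein triacetate F3.
- Stille coupling with tributyl(3-methylbut-2-en-1-yl)stannane (Pd(PPh3)4, DMF, 100 °C) gives isowighteone triacetate F4.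
- K2CO3/MeOH (0 °C to rt) returns 7.

**3. Step 1.**
- Risks: the acylation may be incomplete, or tar may form in hot BF3·OEt2 and carry into the ring closure.
- The fallback sets out from 1 and comes back at 3, which is now isolated and purified.
- 4-Hydroxyphenylacetonitrile is brominated (NBS, MeCN, 0 °C) to 2-(3-bromo-4-hydroxyphenyl)acetonitrile F5.
- A Houben–Hoesch reaction of F5 with 1 (dry HCl, ZnCl2, Et2O, 0 °C) precipitates the ketiminium chloride F6.
- Boiling water hydrolyses F6 to 3.
- Pure 3 is closed to 5 with the DMF/MsCl/BF3·OEt2 stage of step 1, run as a separate operation.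

## Further compounds
F1 | step 3 | 7,4'-bis-O-(tert-butyldimethylsilyl)isowighteone | CC(C)=CCc1cc(-c2coc3cc(O[Si](C)(C)C(C)(C)C)cc(O)c3c2=O)ccc1O[Si](C)(C)C(C)(C)C
F2 | step 3 | (S)-epoxide of 7,4'-bis-O-TBS-isowighteone | CC1(C)O[C@H]1Cc1cc(-c2coc3cc(O[Si](C)(C)C(C)(C)C)cc(O)c3c2=O)ccc1O[Si](C)(C)C(C)(C)C
F3 | step 2 | 3'-bromogenistein triacetate | CC(=O)Oc1ccc(cc1Br)-c1coc2cc(OC(C)=O)cc(OC(C)=O)c2c1=O
F4 | step 2 | isowighteone triacetate | CC(C)=CCc1cc(-c2coc3cc(OC(C)=O)cc(OC(C)=O)c3c2=O)ccc1OC(C)=O
F5 | step 1 | 2-(3-bromo-4-hydroxyphenyl)acetonitrile | N#CCc1ccc(O)c(Br)c1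
F6 | step 1 | 2-(3-bromo-4-hydroxyphenyl)-1-(2,4,6-trihydroxyphenyl)ethan-1-iminium chloride | [Cl-].[NH2+]=C(Cc1ccc(O)c(Br)c1)c1c(O)cc(O)cc1O
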